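Its constants are assumed; what happens was integrated by code.

Q is charged at less than X (0.050 M against 0.0750 M), so Q is the limiting reagent and you keep the books on it.

common to all: X 0.0750 M; L 0.25 mM; time 4.0 min

| flask | Q | remark | temperature |
|---|---|---|---|
| zeta | 0.050 M (fed, over 2.5 min) | the addition at −20 °C, then warmed to 20 °C; the feed brings no volume worth counting |  |
| gamma | 0.050 M (fed, over 2.5 min) | all else is in the flask from the start; the feed brings no volume worth counting | 20 °C |
| beta | 0.050 M (in portions, 3, over 2.5 min) | first portion at the start, last at 2.5 min | 20 °C |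
| alpha | 0.050 M | everything together at the start | 20 °C |

    Q + X + L → L + G (k1 = 153 L² mol⁻² s⁻¹, Ea1 = 41.0 kJ mol⁻¹)
    D ⇌ G, rate k2*(cs2 - [G]) while solid is left; crystals form when [G] > cs2 (cs2 = 12 mM, k2 = 0.0357 s⁻¹)
    Q + X → Q.X (k3 = 0.0712 L mol⁻¹ s⁻¹, Ea3 = 48.0 kJ mol⁻¹)
    (constants at 20 °C)

- for G the D are counted in
- as a solid, counted per litre of solution: D
- the list of constants is for 20 °C, to be carried to other temperatures by the activation energies

1. the best flask by amount of G, in percent of the Q charged; "all alike" if 1.5 percentage points covers them all (zeta / gamma / beta / alpha / all alike)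
2. amount of G at the end, in percent of the Q charged, zeta
3. amount of G at the end, in percent of the Q charged, gamma
4. amount of G at the end, in percent of the Q charged, beta
5. amount of G at the end, in percent of the Q charged, alpha

Each Q that reacts takes one X by one of two steps, and both rates carry cQ·cX. L stands on both sides of its step, so at 20 °C you split the Q used like this:

share = 153 L² mol⁻² s⁻¹ × 0.25 mM / (153 L² mol⁻² s⁻¹ × 0.25 mM + 0.0712 L mol⁻¹ s⁻¹) = 34.9%

That is the G share, the part of the Q used that ends as G. D counts in G, so it needs no entry of its own.

Now for the Q left in alpha. One X goes with each Q, so cX − cQ stays at 0.0250 M. In logarithms the reckoning is a straight line: ln(cX/cQ) climbs steadily, at that gap times the summed constant 0.109 L mol⁻¹ s⁻¹.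

climb over 4.0 min = 0.657

cX/cQ at the end = (0.0750 M / 0.050 M) × e^climb = 2.89

With the gap, that puts cQ at 0.0132 M. My ledger for alpha reads:

Q left: 26.4%

G: 25.7%

Q.X: 47.9%

Total: 100%

In gamma and beta, Q waits on average 1.25 min before it is in the flask, so I reckon each as alpha run for 2.75 min, which gives G 22.1%. In zeta I leave the cold stretch out and count 1.50 min at 20 °C, which gives G 15.9%. My pick is alpha.

The forecast names alpha, with 16.7% for zeta, 21.6% for gamma, 21.2% for beta and 25.7% for alpha. Its ground: “Both routes are first order in Q and in X, so Q-feeding cannot change selectivity”. Its figures for zeta, gamma and beta differ from my rougher ones.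

The simulation gives alpha, with 16.7% for zeta, 21.6% for gamma, 21.2% for beta and 25.7% for alpha.

In alpha the path to Q.X used X 1.9 times as fast as the path to G at 1.08 min, and used Q 1.9 times as fast at 4.00 min; the G share stands for 1.87, a figure from the same constants and so no check. At the end alpha holds 26% of its Q unused, less than the 53% in zeta.

Take the neighbour flask, alpha with 1.5 × 10⁻⁴ M of L. The G share falls to 24.4%, the same logarithm leaves 30.5% of Q, and G comes to 17.0%. The simulation of that flask gives 16.9% of G, with 31% of Q left.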